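**Retrosynthetic overview**
1. Ring A is a phloroglucinol whose ether carbon C1' sits between the hydroxyl carbons C2' and C6', with the third OH at C4'. This is the pattern a malonate leaves when its central carbon keeps a substituent and its two ester carbons become ring carbons. Cutting C2'–C3' and C5'–C6' gives a diethyl aryloxymalonate and diethyl 3-oxopentanedioate.
2. The aryloxymalonate comes from O-alkylation of the permethylated ring BCDE tetramer phenol at an sp3 carbon, so the most crowded ether (ring A–O–ring B) is never made by aryl–oxygen coupling.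
3. The tetramer is assembled from the ring E end (E, D, C, B) by three Ullmann etherifications with commercial bromobenzaldehydes; each formyl group becomes the next phenol by Baeyer–Villiger oxidation.
4. Rings B to E are bought as arenes; ring A is the only ring formed, and it is formed last (step 8). Saponification/decarboxylation and BBr3 demethylation finish the route.

Key step: step 8

Remark: the target has no stereocentre, so only constitution has to be controlled; rings are lettered A (phloroglucinol end) to E (3,4,5-trihydroxyphenoxy end), and Ar denotes the aryl group of phenol 12 without its OH.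

**Step 1**
Reactants: 1 3,4,5-trimethoxyphenol; 2 2-bromo-3,4,5-trimethoxybenzaldehyde
Product: 3 3,4,5-trimethoxy-2-(3,4,5-trimethoxyphenoxy)benzaldehyde
Conditions: CuI (10 mol%), N,N-dimethylglycine hydrochloride (30 mol%), Cs2CO3, 1,4-dioxane, 100 °C, argon
Reagents that add atoms: none
Why: Copper-catalysed Ullmann diaryl ether synthesis, in which the unhindered electron-rich phenoxide of 1 displaces bromide from 2, whose C–Br bond is activated by the ortho formyl group, while the non-enolisable aldehyde tolerates the carbonate base.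

**Step 2**
Reactants: 3 3,4,5-trimethoxy-2-(3,4,5-trimethoxyphenoxy)benzaldehyde
Product: 5 3,4,5-trimethoxy-2-(3,4,5-trimethoxyphenoxy)phenol, via aryl formate 4 (not isolated)
Conditions: mCPBA, CH2Cl2, 0 °C to rt; then K2CO3 (cat.), MeOH, rt
Reagents that add atoms: mCPBA (3-chloroperoxybenzoic acid), OOC(=O)c1cccc(Cl)c1
Why: Baeyer–Villiger (Dakin-type) oxidation, in which the aryl group with its ortho aryloxy and para methoxy donors migrates in preference to hydrogen to give the formate, and mild methanolysis then frees the phenol without touching methyl or diaryl ethers.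

**Step 3**
Reactants: 5 3,4,5-trimethoxy-2-(3,4,5-trimethoxyphenoxy)phenol; 6 4-bromo-3,5-dimethoxybenzaldehyde
Product: 7 3,5-dimethoxy-4-[3,4,5-trimethoxy-2-(3,4,5-trimethoxyphenoxy)phenoxy]benzaldehyde
Conditions: CuI (20 mol%), picolinic acid (40 mol%), K3PO4, DMSO, 100 °C, argon
Reagents that add atoms: none
Why: Ullmann etherification with a ligand suited to hindered partners, where the para formyl group lowers the electron density at the doubly ortho-methoxylated C–Br carbon and the phenoxide of 5 carries only one ortho substituent.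

**Step 4**
Reactants: 7 3,5-dimethoxy-4-[3,4,5-trimethoxy-2-(3,4,5-trimethoxyphenoxy)phenoxy]benzaldehyde
Product: 9 3,5-dimethoxy-4-[3,4,5-trimethoxy-2-(3,4,5-trimethoxyphenoxy)phenoxy]phenol, via aryl formate 8 (not isolated)
Conditions: mCPBA, CH2Cl2, 0 °C to rt; then K2CO3 (cat.), MeOH, rt
Reagents that add atoms: mCPBA (3-chloroperoxybenzoic acid), OOC(=O)c1cccc(Cl)c1
Why: Baeyer–Villiger oxidation of a 4-aryloxy-3,5-dimethoxybenzaldehyde, which should follow the known conversion of 3,4,5-trimethoxybenzaldehyde into its phenol because the para oxygen donor again favours aryl migration.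

**Step 5**
Reactants: 9 3,5-dimethoxy-4-[3,4,5-trimethoxy-2-(3,4,5-trimethoxyphenoxy)phenoxy]phenol; 2 2-bromo-3,4,5-trimethoxybenzaldehyde
Product: 10 2-{3,5-dimethoxy-4-[3,4,5-trimethoxy-2-(3,4,5-trimethoxyphenoxy)phenoxy]phenoxy}-3,4,5-trimethoxybenzaldehyde
Conditions: CuI (10 mol%), N,N-dimethylglycine hydrochloride (30 mol%), Cs2CO3, 1,4-dioxane, 100 °C, argon
Reagents that add atoms: none
Why: Ullmann etherification as in step 1, favoured because the phenol oxygen of 9 has hydrogen at both ortho positions and the bromide is activated by its ortho formyl group.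

**Step 6**
Reactants: 10 2-{3,5-dimethoxy-4-[3,4,5-trimethoxy-2-(3,4,5-trimethoxyphenoxy)phenoxy]phenoxy}-3,4,5-trimethoxybenzaldehyde
Product: 12 2-{3,5-dimethoxy-4-[3,4,5-trimethoxy-2-(3,4,5-trimethoxyphenoxy)phenoxy]phenoxy}-3,4,5-trimethoxyphenol (ArOH), via aryl formate 11 (not isolated)
Conditions: mCPBA, CH2Cl2, 0 °C to rt; then K2CO3 (cat.), MeOH, rt
Reagents that add atoms: mCPBA (3-chloroperoxybenzoic acid), OOC(=O)c1cccc(Cl)c1
Why: Baeyer–Villiger oxidation on the same ring type as in step 2, so the same migration preference should deliver the ring B phenol.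

**Step 7**
Reactants: 12 permethylated ring BCDE tetramer phenol ArOH; 13 diethyl chloromalonate
Product: 14 diethyl 2-(ArO)propanedioate
Conditions: K2CO3, acetone, reflux
Reagents that add atoms: none
Why: Williamson-type SN2 O-alkylation at the doubly activated sp3 carbon of the halomalonate, a known route to aryloxymalonates from ortho-substituted phenols; the chloro compound is chosen so that no halogen is transferred to the electron-rich ring.

**Step 8**
Reactants: 14 diethyl 2-(ArO)propanedioate; 15 diethyl 3-oxopentanedioate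
Product: 17 diethyl 5-(ArO)-2,4,6-trihydroxybenzene-1,3-dicarboxylate, via acyclic Claisen adduct 16 (not isolated)
Conditions: 15 (1.5 equiv), NaOEt (3 equiv), EtOH, rt; add 14 in toluene, distil off EtOH, 110 °C; then cold aq. HCl
Reagents that add atoms: none
Why: The sodium enolate of 15, whose ketone is masked so that self-aldol is held back, is C-acylated at C2 by one ester group of 14 in a crossed Claisen condensation to give 16, and the second carbanion at C4 of the ketodiester unit then attacks the remaining malonate ester in a Dieckmann acylation, so that the C2'–C3' and C5'–C6' bonds of ring A are formed. The ring closure is 6-exo-trig at the ester carbonyl, and loss of the second ethanol followed by triple enolisation gives the aromatic triol diester as its sodium salt, a sink that draws the reversible acylations forward. The closest known reaction is the alkoxide-mediated condensation of malonic esters with 3-oxoglutaric esters to phloroglucinol dicarboxylates, the laboratory counterpart of triketide folding. No stereocentre is formed, and because both partners are symmetric about their central carbon no regiochemical question arises. The selectivity needed is C- over O-acylation and cross- over self-condensation: the chelated sodium enolate reacts through carbon, any pyranone from O-acylation is reopened by ethoxide under these equilibrating conditions, and the α-aryloxy esters of 14 are better acyl acceptors than plain malonate esters while 14, being less acidic than 15, stays largely un-enolised.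

**Step 9**
Reactants: 17 diethyl 5-(ArO)-2,4,6-trihydroxybenzene-1,3-dicarboxylate
Product: 19 2-(ArO)benzene-1,3,5-triol, via dicarboxylic acid 18 (not isolated)
Conditions: KOH (2 M aq., degassed), EtOH, reflux, argon; then aq. HCl to pH 1, 70 °C
Reagents that add atoms: none
Why: Ester saponification followed by decarboxylation, which is easy for 2,4,6-trihydroxybenzoic acids because ipso-protonation gives a β-keto acid tautomer; aryl and methyl ethers are inert and air is excluded to protect the phloroglucinolate.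

**Step 10**
Reactants: 19 2-(ArO)benzene-1,3,5-triol
Product: 20 2-(3,4,5-trihydroxy-2-{3,5-dihydroxy-4-[3,4,5-trihydroxy-2-(3,4,5-trihydroxyphenoxy)phenoxy]phenoxy}phenoxy)benzene-1,3,5-triol (target)
Conditions: BBr3 (excess), CH2Cl2, −78 °C to rt; then ice water; degassed work-up
Reagents that add atoms: none
Why: Lewis-acid ether cleavage with BBr3, in which bromide attacks the methyl carbon of each boron-complexed aryl methyl ether, whereas the diaryl ether oxygens carry no sp3 carbon and should stay intact; hydrolysis of the aryl borates frees the fourteen hydroxyl groups.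

**Compound list**
Ar = 2-{3,5-dimethoxy-4-[3,4,5-trimethoxy-2-(3,4,5-trimethoxyphenoxy)phenoxy]phenoxy}-3,4,5-trimethoxyphenyl

1 | 3,4,5-trimethoxyphenol | COc1cc(O)cc(OC)c1OC | starting material
2 | 2-bromo-3,4,5-trimethoxybenzaldehyde | O=Cc1cc(OC)c(OC)c(OC)c1Br | starting material
3 | 3,4,5-trimethoxy-2-(3,4,5-trimethoxyphenoxy)benzaldehyde | O=Cc1cc(OC)c(OC)c(OC)c1Oc1cc(OC)c(OC)c(OC)c1 | intermediate
4 | 3,4,5-trimethoxy-2-(3,4,5-trimethoxyphenoxy)phenyl formate | O=COc1cc(OC)c(OC)c(OC)c1Oc1cc(OC)c(OC)c(OC)c1 | intermediate (not isolated)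
5 | 3,4,5-trimethoxy-2-(3,4,5-trimethoxyphenoxy)phenol | Oc1cc(OC)c(OC)c(OC)c1Oc1cc(OC)c(OC)c(OC)c1 | intermediate
6 | 4-bromo-3,5-dimethoxybenzaldehyde | O=Cc1cc(OC)c(Br)c(OC)c1 | starting material
7 | 3,5-dimethoxy-4-[3,4,5-trimethoxy-2-(3,4,5-trimethoxyphenoxy)phenoxy]benzaldehyde | O=Cc1cc(OC)c(Oc2cc(OC)c(OC)c(OC)c2Oc2cc(OC)c(OC)c(OC)c2)c(OC)c1 | intermediate
8 | 3,5-dimethoxy-4-[3,4,5-trimethoxy-2-(3,4,5-trimethoxyphenoxy)phenoxy]phenyl formate | O=COc1cc(OC)c(Oc2cc(OC)c(OC)c(OC)c2Oc2cc(OC)c(OC)c(OC)c2)c(OC)c1 | intermediate (not isolated)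
9 | 3,5-dimethoxy-4-[3,4,5-trimethoxy-2-(3,4,5-trimethoxyphenoxy)phenoxy]phenol | Oc1cc(OC)c(Oc2cc(OC)c(OC)c(OC)c2Oc2cc(OC)c(OC)c(OC)c2)c(OC)c1 | intermediate
10 | 2-{3,5-dimethoxy-4-[3,4,5-trimethoxy-2-(3,4,5-trimethoxyphenoxy)phenoxy]phenoxy}-3,4,5-trimethoxybenzaldehyde | O=Cc1cc(OC)c(OC)c(OC)c1Oc1cc(OC)c(Oc2cc(OC)c(OC)c(OC)c2Oc2cc(OC)c(OC)c(OC)c2)c(OC)c1 | intermediate
11 | 2-{3,5-dimethoxy-4-[3,4,5-trimethoxy-2-(3,4,5-trimethoxyphenoxy)phenoxy]phenoxy}-3,4,5-trimethoxyphenyl formate | O=COc1cc(OC)c(OC)c(OC)c1Oc1cc(OC)c(Oc2cc(OC)c(OC)c(OC)c2Oc2cc(OC)c(OC)c(OC)c2)c(OC)c1 | intermediate (not isolated)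
12 | 2-{3,5-dimethoxy-4-[3,4,5-trimethoxy-2-(3,4,5-trimethoxyphenoxy)phenoxy]phenoxy}-3,4,5-trimethoxyphenol (ArOH) | Oc1cc(OC)c(OC)c(OC)c1Oc1cc(OC)c(Oc2cc(OC)c(OC)c(OC)c2Oc2cc(OC)c(OC)c(OC)c2)c(OC)c1 | intermediate
13 | diethyl chloromalonate | CCOC(=O)C(Cl)C(=O)OCC | starting material
14 | diethyl 2-(ArO)propanedioate | CCOC(=O)C(Oc1cc(OC)c(OC)c(OC)c1Oc1cc(OC)c(Oc2cc(OC)c(OC)c(OC)c2Oc2cc(OC)c(OC)c(OC)c2)c(OC)c1)C(=O)OCC | intermediate
15 | diethyl 3-oxopentanedioate | CCOC(=O)CC(=O)CC(=O)OCC | starting material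
16 | triethyl 1-(ArO)-2,4-dioxopentane-1,3,5-tricarboxylate | CCOC(=O)C(Oc1cc(OC)c(OC)c(OC)c1Oc1cc(OC)c(Oc2cc(OC)c(OC)c(OC)c2Oc2cc(OC)c(OC)c(OC)c2)c(OC)c1)C(=O)C(C(=O)OCC)C(=O)CC(=O)OCC | intermediate (not isolated)
17 | diethyl 5-(ArO)-2,4,6-trihydroxybenzene-1,3-dicarboxylate | CCOC(=O)c1c(O)c(C(=O)OCC)c(O)c(Oc2cc(OC)c(OC)c(OC)c2Oc2cc(OC)c(Oc3cc(OC)c(OC)c(OC)c3Oc3cc(OC)c(OC)c(OC)c3)c(OC)c2)c1O | intermediate
18 | 5-(ArO)-2,4,6-trihydroxybenzene-1,3-dicarboxylic acid | OC(=O)c1c(O)c(C(=O)O)c(O)c(Oc2cc(OC)c(OC)c(OC)c2Oc2cc(OC)c(Oc3cc(OC)c(OC)c(OC)c3Oc3cc(OC)c(OC)c(OC)c3)c(OC)c2)c1O | intermediate (not isolated)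
19 | 2-(ArO)benzene-1,3,5-triol | Oc1cc(O)c(Oc2cc(OC)c(OC)c(OC)c2Oc2cc(OC)c(Oc3cc(OC)c(OC)c(OC)c3Oc3cc(OC)c(OC)c(OC)c3)c(OC)c2)c(O)c1 | intermediate
20 | 2-(3,4,5-trihydroxy-2-{3,5-dihydroxy-4-[3,4,5-trihydroxy-2-(3,4,5-trihydroxyphenoxy)phenoxy]phenoxy}phenoxy)benzene-1,3,5-triol | Oc1cc(O)c(Oc2cc(O)c(O)c(O)c2Oc2cc(O)c(Oc3cc(O)c(O)c(O)c3Oc3cc(O)c(O)c(O)c3)c(O)c2)c(O)c1 | target

**Step count**
Total: 10 steps. Longest linear sequence: 10 steps (from 1 to 20).

**Steps most likely to fail**

Step 8 (benzannulation). The crossed Claisen acylation may stall because the acyl acceptor is drained by enolisation or by ethoxide-induced loss of an ethoxycarbonyl group. It may also be overtaken by self-condensation of the ketodiester or by O-acylation. The fallback sets out from phenol 12 and attaches ring A ready-made by Ullmann etherification with 2-bromo-1,3,5-trimethoxybenzene (CuI, picolinic acid, K3PO4, DMSO, 110 °C), a known way to 2,4,6-trimethoxyphenyl ethers. This should give the fully methylated pentamer 2-(ArO)-1,3,5-trimethoxybenzene F1. Cleavage of its fourteen methyl ethers with BBr3 (CH2Cl2, −78 °C to rt, then ice water) comes back to the route at the target 20.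

Step 3 (hindered Ullmann coupling). Catalyst turnover at the doubly ortho-methoxylated C–Br bond may be slow with the bulky phenoxide, so that protodebromination of the bromide and base-induced disproportionation of its formyl group outrun the coupling. The fallback sets out from phenol 5 and removes the aldehyde from the coupling step. Aldehyde-free 2-iodo-1,3-dimethoxybenzene is used in excess under forcing Ullmann conditions (CuI, 2,2,6,6-tetramethylheptane-3,5-dione, Cs2CO3, NMP, 130 °C) to give 1-(2,6-dimethoxyphenoxy)-3,4,5-trimethoxy-2-(3,4,5-trimethoxyphenoxy)benzene F2. Sterically controlled C–H borylation ([Ir(OMe)(cod)]2, 4,4'-di-tert-butyl-2,2'-bipyridine, B2pin2, THF, 80 °C) can reach only the one C–H of F2 that has no ortho substituent, para to the ether oxygen of the new ring C. It should give the pinacol boronate 2-{3,5-dimethoxy-4-[3,4,5-trimethoxy-2-(3,4,5-trimethoxyphenoxy)phenoxy]phenyl}-4,4,5,5-tetramethyl-1,3,2-dioxaborolane F3. Oxidation of the C–B bond with KHSO5 (Oxone) in acetone/water comes back to the route at phenol 9, replacing steps 3 and 4.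

Step 10 (global demethylation). Cleavage of eleven methyl ethers may stop short at the crowded inner methoxy groups, and the free polyphenol may oxidise in air during chromatographic purification. The fallback sets out from 19 and changes how the product is isolated. After BBr3 cleavage the crude phenol is not purified but acetylated at once (Ac2O, pyridine, rt) to the air-stable tetradecaacetate of the target F4. F4 is purified on silica, and under-cleaved fractions are separated and returned to BBr3. Acid methanolysis of pure F4 (HCl, degassed MeOH, 40 °C, argon) comes back to the route at 20.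

**Further compounds**
F1 | step 8 | 2-(2-{3,5-dimethoxy-4-[3,4,5-trimethoxy-2-(3,4,5-trimethoxyphenoxy)phenoxy]phenoxy}-3,4,5-trimethoxyphenoxy)-1,3,5-trimethoxybenzene | COc1cc(OC)c(Oc2cc(OC)c(OC)c(OC)c2Oc2cc(OC)c(Oc3cc(OC)c(OC)c(OC)c3Oc3cc(OC)c(OC)c(OC)c3)c(OC)c2)c(OC)c1
F2 | step 3 | 1-(2,6-dimethoxyphenoxy)-3,4,5-trimethoxy-2-(3,4,5-trimethoxyphenoxy)benzene | COc1cccc(OC)c1Oc1cc(OC)c(OC)c(OC)c1Oc1cc(OC)c(OC)c(OC)c1
F3 | step 3 | 2-{3,5-dimethoxy-4-[3,4,5-trimethoxy-2-(3,4,5-trimethoxyphenoxy)phenoxy]phenyl}-4,4,5,5-tetramethyl-1,3,2-dioxaborolane | COc1cc(B2OC(C)(C)C(C)(C)O2)cc(OC)c1Oc1cc(OC)c(OC)c(OC)c1Oc1cc(OC)c(OC)c(OC)c1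
F4 | step 10 | tetradecaacetate of the target (every hydroxyl of 20 as its acetate) | CC(=O)Oc1cc(OC(C)=O)c(Oc2cc(OC(C)=O)c(OC(C)=O)c(OC(C)=O)c2Oc2cc(OC(C)=O)c(Oc3cc(OC(C)=O)c(OC(C)=O)c(OC(C)=O)c3Oc3cc(OC(C)=O)c(OC(C)=O)c(OC(C)=O)c3)c(OC(C)=O)c2)c(OC(C)=O)c1
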